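**Retrosynthetic overview**

1. Nymphaeol A is reached by global MOM removal after hydrolysis of a C4 spiro-1,3-dithiane. Ring C therefore passes through all base chemistry with its ketone masked, so C2 cannot epimerise by retro-oxa-Michael opening.
2. Ring C is made by a one-pot union of two halves that forms C3–C4 and O1–C8a. The lithiated 2-aryl-1,3-dithiane of ring A (masked C4 acyl anion, fluorine on C8a) opens the ring B (R)-aryloxirane at its CH2 (C3). The C2 alkoxide released then closes onto C8a by SNAr.
3. Enabling feature: ring C is a β-aryloxy ketone whose carbonyl carbon C4 is 1,3 to the oxygen-bearing C2 and, through C4a, ortho to the O1-bearing C8a. The ring A oxygens at C5 and C7 are meta to C8a and so do not disfavour the Meisenheimer intermediate.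
4. Ring A half: the geranyl carbon C6 lies on the mirror axis of 5-fluororesorcinol bis-MOM ether, so two successive ortho-metalations leave no 6- versus 8-geranyl question. Ring B half: asymmetric transfer hydrogenation of a commercial α-chloroketone, then oxirane closure.
5. Ring order: rings A and B are bought as benzenes; ring C is the only ring formed, in step 7.

Key step: step 7

Remark: the target is the (2S)-flavanone; 5-fluororesorcinol, geranyl bromide, 1,3-dithiane and 2-chloro-3',4'-dihydroxyacetophenone are taken as commercial.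

**Route**

Step 1
Reactants: 1 5-fluorobenzene-1,3-diol
Product: 2 1-fluoro-3,5-bis(methoxymethoxy)benzene
Conditions: MOMCl, i-Pr2NEt, CH2Cl2, 0 °C → rt
Reagents that add atoms: chloromethyl methyl ether (MOMCl), COCCl
Why: Williamson-type O-alkylation (MOM protection) turns both phenols into base-stable ortho-directing groups on a ring that keeps its mirror symmetry.

Step 2
Reactants: 2 1-fluoro-3,5-bis(methoxymethoxy)benzene; 3 geranyl bromide, (2E)-1-bromo-3,7-dimethylocta-2,6-diene
Product: 5 2-[(2E)-3,7-dimethylocta-2,6-dien-1-yl]-5-fluoro-1,3-bis(methoxymethoxy)benzene, via aryllithium 4 (not isolated)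
Conditions: n-BuLi, Et2O, 0 °C; then CuI (10 mol%), geranyl bromide, THF, −78 °C → rt
Reagents that add atoms: none
Why: Directed ortho-metalation at the carbon flanked by the two chelating OMOM groups, then copper-catalysed SN2 allylation of the aryllithium with the primary allylic bromide, should place the geranyl chain on the symmetry axis with the E-alkene unchanged.

Step 3
Reactants: 5 2-[(2E)-3,7-dimethylocta-2,6-dien-1-yl]-5-fluoro-1,3-bis(methoxymethoxy)benzene
Product: 8 2-{3-[(2E)-3,7-dimethylocta-2,6-dien-1-yl]-6-fluoro-2,4-bis(methoxymethoxy)phenyl}-1,3-dithiane, via aryllithium 6 (not isolated), via arylmagnesium bromide 7 (not isolated)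
Conditions: n-BuLi, THF, −78 °C; MgBr2·OEt2, −78 °C; then 2-chloro-1,3-dithiane (from 1,3-dithiane + NCS, benzene, rt), −78 → 0 °C
Reagents that add atoms: 2-chloro-1,3-dithiane, ClC1SCCCS1 (made in the flask from 1,3-dithiane, C1CSCSC1, and N-chlorosuccinimide, O=C1CCC(=O)N1Cl)
Why: A second directed ortho-metalation can only occur at one of the two equivalent C–H positions flanked by F and OMOM, and after transmetalation to magnesium (which suppresses loss of LiF to an aryne) the aryl Grignard reagent couples with 2-chloro-1,3-dithiane, a known formyl cation equivalent toward Grignard reagents, so the 2-aryl-1,3-dithiane forms without any acid that would endanger the MOM ethers or the geranyl chain.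

Step 4
Reactants: 9 2-chloro-1-(3,4-dihydroxyphenyl)ethan-1-one
Product: 10 2-chloro-1-[3,4-bis(methoxymethoxy)phenyl]ethan-1-one
Conditions: MOMCl, i-Pr2NEt, CH2Cl2, 0 °C → rt
Reagents that add atoms: chloromethyl methyl ether (MOMCl), COCCl
Why: O-alkylation (MOM protection) of the catechol with the highly reactive chloromethyl ether under a hindered amine base should outrun self-alkylation by the phenacyl chloride.

Step 5
Reactants: 10 2-chloro-1-[3,4-bis(methoxymethoxy)phenyl]ethan-1-one
Product: 11 (1R)-2-chloro-1-[3,4-bis(methoxymethoxy)phenyl]ethan-1-ol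
Conditions: Cp*RhCl[(S,S)-TsDPEN] (0.5 mol%), HCO2H–Et3N (5:2), EtOAc, rt
Reagents that add atoms: none
Why: Noyori asymmetric transfer hydrogenation of the aryl chloromethyl ketone; the (S,S)-TsDPEN catalyst delivers hydride to the same ketone face as in its reduction of acetophenone to (S)-1-phenylethanol, which here is the (R)-chlorohydrin because CH2Cl outranks aryl, so the future C2 stereocentre is set in this step.

Step 6
Reactants: 11 (1R)-2-chloro-1-[3,4-bis(methoxymethoxy)phenyl]ethan-1-ol
Product: 12 (2R)-2-[3,4-bis(methoxymethoxy)phenyl]oxirane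
Conditions: KOt-Bu, THF, 0 °C (product filtered through basic alumina and used directly)
Reagents that add atoms: none
Why: Intramolecular Williamson etherification (3-exo-tet) of the chlorohydrin alkoxide closes the oxirane without touching the stereocentre, so the (R) configuration is retained.

Step 7
Reactants: 8 2-{3-[(2E)-3,7-dimethylocta-2,6-dien-1-yl]-6-fluoro-2,4-bis(methoxymethoxy)phenyl}-1,3-dithiane; 12 (2R)-2-[3,4-bis(methoxymethoxy)phenyl]oxirane
Product: 15 (2S)-2-[3,4-bis(methoxymethoxy)phenyl]-6-[(2E)-3,7-dimethylocta-2,6-dien-1-yl]-5,7-bis(methoxymethoxy)-2,3-dihydrospiro[chromene-4,2'-[1,3]dithiane], via lithiodithiane 13 (not isolated), via lithium alkoxide 14 (not isolated)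
Conditions: n-BuLi (1.0 equiv), THF–HMPA (10:1), −78 °C; then 12, −78 → 0 °C; then 55 °C
Reagents that add atoms: none
Why: Deprotonation of the dithiane C–H, the most acidic C–H of 8, gives the masked C4 acyl anion 13, which opens oxirane 12 by SN2 attack at the unsubstituted CH2 to form the C3–C4 bond and release the C2 lithium alkoxide 14; on warming in THF–HMPA this alkoxide displaces fluoride at C8a by intramolecular SNAr and forms the O1–C8a bond. The closest known reaction types are the Corey–Seebach alkylation of 2-aryl-2-lithio-1,3-dithianes with terminal epoxides and the alkoxide SNAr closure of 1-aryl-3-(2-fluorophenyl)propan-1-ols to flavans. Ring C is the only ring closed, as a six-membered ring by 6-exo-trig addition–elimination at the arene carbon, helped by the gem-dithio (Thorpe–Ingold) effect and by the meta placement of the C5 and C7 oxygens relative to C8a. No new stereocentre is created: C2 comes from 12 and none of its bonds is broken, so (R)-12 maps onto (2S)-15, the descriptor changing only because the CIP ranking of the CH2 and aryl branches swaps. The step needs opening at CH2 and not at the benzylic carbon, which the bulk of the tertiary dithianyl anion and the absence of any Lewis acid should secure. It also needs the alkoxide to be the only base present during heating, which protects the benzylic-allylic CH2 of the geranyl chain from isomerisation and, with C4 still a dithioketal, excludes retro-aldol or retro-oxa-Michael loss of configuration.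

Step 8
Reactants: 15 (2S)-2-[3,4-bis(methoxymethoxy)phenyl]-6-[(2E)-3,7-dimethylocta-2,6-dien-1-yl]-5,7-bis(methoxymethoxy)-2,3-dihydrospiro[chromene-4,2'-[1,3]dithiane]
Product: 16 (2S)-2-[3,4-bis(methoxymethoxy)phenyl]-6-[(2E)-3,7-dimethylocta-2,6-dien-1-yl]-5,7-bis(methoxymethoxy)-2,3-dihydro-4H-chromen-4-one
Conditions: MeI, CaCO3, MeCN–H2O (9:1), 45 °C
Reagents that add atoms: water, O
Why: Alkylative dithioketal hydrolysis (S-methylation, ionisation to an aryl-stabilised thionium ion, capture by water) under CaCO3 buffering unmasks the C4 ketone without acid, strong base or oxidant, so the alkenes, the MOM ethers and the C2 stereocentre should be untouched.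

Step 9
Reactants: 16 (2S)-2-[3,4-bis(methoxymethoxy)phenyl]-6-[(2E)-3,7-dimethylocta-2,6-dien-1-yl]-5,7-bis(methoxymethoxy)-2,3-dihydro-4H-chromen-4-one
Product: 17 nymphaeol A, (2S)-2-(3,4-dihydroxyphenyl)-6-[(2E)-3,7-dimethylocta-2,6-dien-1-yl]-5,7-dihydroxy-2,3-dihydro-4H-chromen-4-one
Conditions: 3 M aq. HCl, MeOH, 50 °C
Reagents that add atoms: none
Why: Acid-catalysed acetal methanolysis removes all four MOM groups under conditions that have precedent for prenylated and geranylated flavanones, the flavanone C2 being configurationally stable in acid.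

**Compound list**

1 | 5-fluorobenzene-1,3-diol (5-fluororesorcinol) | Oc1cc(O)cc(F)c1 | starting material
2 | 1-fluoro-3,5-bis(methoxymethoxy)benzene | COCOc1cc(F)cc(OCOC)c1 | intermediate
3 | geranyl bromide, (2E)-1-bromo-3,7-dimethylocta-2,6-diene | CC(C)=CCC/C(C)=C/CBr | starting material
4 | [4-fluoro-2,6-bis(methoxymethoxy)phenyl]lithium | [Li]c1c(OCOC)cc(F)cc1OCOC | intermediate
5 | 2-[(2E)-3,7-dimethylocta-2,6-dien-1-yl]-5-fluoro-1,3-bis(methoxymethoxy)benzene | CC(C)=CCC/C(C)=C/Cc1c(OCOC)cc(F)cc1OCOC | intermediate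
6 | {3-[(2E)-3,7-dimethylocta-2,6-dien-1-yl]-6-fluoro-2,4-bis(methoxymethoxy)phenyl}lithium | CC(C)=CCC/C(C)=C/Cc1c(OCOC)cc(F)c([Li])c1OCOC | intermediate
7 | {3-[(2E)-3,7-dimethylocta-2,6-dien-1-yl]-6-fluoro-2,4-bis(methoxymethoxy)phenyl}magnesium bromide | CC(C)=CCC/C(C)=C/Cc1c(OCOC)cc(F)c([Mg]Br)c1OCOC | intermediate
8 | 2-{3-[(2E)-3,7-dimethylocta-2,6-dien-1-yl]-6-fluoro-2,4-bis(methoxymethoxy)phenyl}-1,3-dithiane | CC(C)=CCC/C(C)=C/Cc1c(OCOC)cc(F)c(C2SCCCS2)c1OCOC | intermediate
9 | 2-chloro-1-(3,4-dihydroxyphenyl)ethan-1-one | O=C(CCl)c1ccc(O)c(O)c1 | starting material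
10 | 2-chloro-1-[3,4-bis(methoxymethoxy)phenyl]ethan-1-one | O=C(CCl)c1ccc(OCOC)c(OCOC)c1 | intermediate
11 | (1R)-2-chloro-1-[3,4-bis(methoxymethoxy)phenyl]ethan-1-ol | ClC[C@@H](c1ccc(OCOC)c(OCOC)c1)O | intermediate
12 | (2R)-2-[3,4-bis(methoxymethoxy)phenyl]oxirane | C1[C@@H](c2ccc(OCOC)c(OCOC)c2)O1 | intermediate
13 | 2-lithio derivative of dithiane 8 | CC(C)=CCC/C(C)=C/Cc1c(OCOC)cc(F)c(C2([Li])SCCCS2)c1OCOC | intermediate
14 | lithium (1S)-1-[3,4-bis(methoxymethoxy)phenyl]-2-(2-{3-[(2E)-3,7-dimethylocta-2,6-dien-1-yl]-6-fluoro-2,4-bis(methoxymethoxy)phenyl}-1,3-dithian-2-yl)ethan-1-olate | CC(C)=CCC/C(C)=C/Cc1c(OCOC)cc(F)c(C2(C[C@@H](c3ccc(OCOC)c(OCOC)c3)O[Li])SCCCS2)c1OCOC | intermediate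
15 | (2S)-2-[3,4-bis(methoxymethoxy)phenyl]-6-[(2E)-3,7-dimethylocta-2,6-dien-1-yl]-5,7-bis(methoxymethoxy)-2,3-dihydrospiro[chromene-4,2'-[1,3]dithiane] | CC(C)=CCC/C(C)=C/Cc1c(OCOC)cc2c(c1OCOC)C1(SCCCS1)C[C@@H](c1ccc(OCOC)c(OCOC)c1)O2 | intermediate
16 | (2S)-2-[3,4-bis(methoxymethoxy)phenyl]-6-[(2E)-3,7-dimethylocta-2,6-dien-1-yl]-5,7-bis(methoxymethoxy)-2,3-dihydro-4H-chromen-4-one | CC(C)=CCC/C(C)=C/Cc1c(OCOC)cc2c(c1OCOC)C(=O)C[C@@H](c1ccc(OCOC)c(OCOC)c1)O2 | intermediate
17 | nymphaeol A, (2S)-2-(3,4-dihydroxyphenyl)-6-[(2E)-3,7-dimethylocta-2,6-dien-1-yl]-5,7-dihydroxy-2,3-dihydro-4H-chromen-4-one | CC(C)=CCC/C(C)=C/Cc1c(O)cc2c(c1O)C(=O)C[C@@H](c1ccc(O)c(O)c1)O2 | target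

**Step count and risks**

Total step count: 9. Longest linear sequence: 6 steps (1, 2, 3, 7, 8, 9; the branch 4, 5, 6 joins at step 7).

Steps most likely to fail:

1. Step 7. What may go wrong: attack of the carbanion at the benzylic oxirane carbon or rearrangement of the electron-rich oxirane before it is opened, and slow fluoride displacement by the lithium alkoxide with decomposition on prolonged heating. Fallback, setting out from chlorohydrin 11 and dithiane 8 and returning at 15: the oxirane is replaced by a protected iodohydrin and the ring closure is run as a separate operation.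
   - Chlorohydrin 11 is silylated (TBSCl, imidazole, DMF) to the (R)-silyl ether chloride F1.
   - Finkelstein exchange (NaI, acetone, reflux) gives the (R)-silyl ether iodide F2.
   - Lithiodithiane 13 (from 8, n-BuLi, THF–HMPA, −78 °C) is alkylated with F2 to the open-chain silyl ether F3.
   - TBAF in THF frees the open-chain alcohol F4.
   - KOt-Bu in THF at 65 °C, without dipolar cosolvent, closes ring C by the established alkoxide SNAr flavan closure to give 15.

2. Step 3. What may go wrong: loss of LiF from the ortho-fluoroaryl metal (aryne formation), lateral metalation at the benzylic-allylic CH2 of the geranyl chain, or halogen–metal exchange with the chlorodithiane instead of C–C coupling. Fallback, setting out from 5 and returning at 8: the carbon is introduced as an aldehyde and converted to the dithiane afterwards.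
   - Ortho-lithiation of 5 (n-BuLi, THF, −78 °C) and quench with DMF gives the aldehyde F5.
   - Thioacetalisation under neutral conditions (1,3-propanedithiol, cat. LiBr, neat, 75 °C, under N2), chosen to spare the MOM ethers and the diene, gives 8.

3. Step 9. What may go wrong: acid-induced cyclisation of the geranyl chain onto the flanking C5 or C7 hydroxyl (chroman formation), addition of HCl or methanol to the alkenes, or partial racemisation through reversible opening of ring C. Fallback, setting out from 16 and returning at 17: the aryl MOM ethers are exchanged for silyl ethers under non-protic conditions.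
   - TESOTf and 2,2'-bipyridyl in CH2Cl2 (0 °C → rt) convert the four aryl MOM ethers directly into the tetrakis(triethylsilyl) ether F6.
   - Buffered fluoride (Et3N·3HF, THF, 0 °C) cleaves the silyl ethers to give 17.

**Further compounds**

F1 | step 7 | tert-butyl{(1R)-2-chloro-1-[3,4-bis(methoxymethoxy)phenyl]ethoxy}dimethylsilane | ClC[C@@H](c1ccc(OCOC)c(OCOC)c1)O[Si](C)(C)C(C)(C)C
F2 | step 7 | tert-butyl{(1R)-2-iodo-1-[3,4-bis(methoxymethoxy)phenyl]ethoxy}dimethylsilane | IC[C@@H](c1ccc(OCOC)c(OCOC)c1)O[Si](C)(C)C(C)(C)C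
F3 | step 7 | 2-{(2S)-2-[3,4-bis(methoxymethoxy)phenyl]-2-[(tert-butyldimethylsilyl)oxy]ethyl}-2-{3-[(2E)-3,7-dimethylocta-2,6-dien-1-yl]-6-fluoro-2,4-bis(methoxymethoxy)phenyl}-1,3-dithiane | CC(C)=CCC/C(C)=C/Cc1c(OCOC)cc(F)c(C2(C[C@@H](c3ccc(OCOC)c(OCOC)c3)O[Si](C)(C)C(C)(C)C)SCCCS2)c1OCOC
F4 | step 7 | (1S)-1-[3,4-bis(methoxymethoxy)phenyl]-2-(2-{3-[(2E)-3,7-dimethylocta-2,6-dien-1-yl]-6-fluoro-2,4-bis(methoxymethoxy)phenyl}-1,3-dithian-2-yl)ethan-1-ol | CC(C)=CCC/C(C)=C/Cc1c(OCOC)cc(F)c(C2(C[C@@H](c3ccc(OCOC)c(OCOC)c3)O)SCCCS2)c1OCOC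
F5 | step 3 | 3-[(2E)-3,7-dimethylocta-2,6-dien-1-yl]-6-fluoro-2,4-bis(methoxymethoxy)benzaldehyde | CC(C)=CCC/C(C)=C/Cc1c(OCOC)cc(F)c(C=O)c1OCOC
F6 | step 9 | (2S)-2-[3,4-bis(triethylsilyloxy)phenyl]-6-[(2E)-3,7-dimethylocta-2,6-dien-1-yl]-5,7-bis(triethylsilyloxy)-2,3-dihydro-4H-chromen-4-one | CC(C)=CCC/C(C)=C/Cc1c(O[Si](CC)(CC)CC)cc2c(c1O[Si](CC)(CC)CC)C(=O)C[C@@H](c1ccc(O[Si](CC)(CC)CC)c(O[Si](CC)(CC)CC)c1)O2
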